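**Retrosynthetic overview**
- The biaryl C5–C1' bond is cut last: an (S)-5-bromo-3,4-dihydroisoquinoline is joined to a 1-naphthyl borate in a one-flask lithiation/borylation/Suzuki–Miyaura coupling.
- The nitrogen ring is cut at the key C3–N bond: acetonitrile displaces the triflate of an (R)-1-arylpropan-2-ol with inversion, and the nitrilium ion then closes C1–C8a (new annulation).
- The carbinol comes from 3,5-dimethoxyphenyl Grignard and (R)-propylene oxide, followed by ring bromination.
- The naphthalene comes from anionic annulation of an ortho-methallyl benzamide, O-methylation and para-bromination.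
- Ring order: the nitrogen ring and the second naphthalene ring are built separately, and the two halves are joined at the end.

Assumption: the SMILES fixes only C3, which is (S), and leaves the biaryl axis open; the route sets (S)-C3 and gives the two atropo-diastereomers together, separable by chromatography if one is wanted.

**Route**

Step 1
Reactants: 1 1-bromo-3,5-dimethoxybenzene; 2 (R)-2-methyloxirane
Product: 4 (R)-1-(3,5-dimethoxyphenyl)propan-2-ol, via arylmagnesium bromide 3 (not isolated)
Conditions: Mg, THF, 45 °C; CuI (10 mol %), then 2, −30 → 0 °C; H2O quench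
Reagents that add atoms: none
Why: Copper-catalysed Grignard opening of a terminal epoxide; the aryl group attacks the unhindered CH2 by SN2, so the stereocentre of 2 is untouched and is carried over as the (R)-carbinol.

Step 2
Reactants: 4 (R)-1-(3,5-dimethoxyphenyl)propan-2-ol
Product: 5 (R)-1-(2-bromo-3,5-dimethoxyphenyl)propan-2-ol
Conditions: NBS (1.0 equiv), MeCN, 0 °C, dark
Reagents that add atoms: N-bromosuccinimide, O=C1CCC(=O)N1Br
Why: Electrophilic aromatic bromination; the position para to one methoxy group and ortho to the side chain is favoured over the position flanked by two methoxy groups, as is usual for 3,5-dimethoxybenzyl systems, and one equivalent of NBS at 0 °C leaves the secondary alcohol alone.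

Step 3
Reactants: 5 (R)-1-(2-bromo-3,5-dimethoxyphenyl)propan-2-ol; 6 acetonitrile (also the solvent)
Product: 9 (S)-5-bromo-6,8-dimethoxy-1,3-dimethyl-3,4-dihydroisoquinoline, via alkyl triflate 7 (not isolated), via nitrilium triflate 8 (not isolated)
Conditions: Tf2O (1.05 equiv), 2,6-di-tert-butyl-4-methylpyridine (2.2 equiv), MeCN/CH2Cl2 1:1, −40 °C, 30 min; then 23 °C (45 °C if needed); aq NaHCO3
Reagents that add atoms: none
Why: Proposed new method: a stereoinvertive dehydrative Ritter/Bischler–Napieralski annulation in which O-triflation gives 7, the solvent nitrile displaces the triflate by SN2 with inversion to form the C3–N bond, and the N-alkylnitrilium 8 closes onto the ring carbon ortho and para to the two methoxy groups to form C1–C8a, so (S)-C3 is set from the (R)-carbinol; the SN2 path should win because both methoxy groups are meta to the ipso carbon and cannot stabilise a phenonium ion, and the hindered pyridine neither alkylates nor promotes E2; the closest known reaction types are the Ritter reaction, the Tf2O-promoted annulation of 2-arylethanols with nitriles to 3,4-dihydroisoquinolines (phenonium pathway, no stereocentre transferred) and the Bischler–Napieralski cyclisation, and a stereospecific version on a chiral secondary carbinol has not been shown.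

Step 4
Reactants: 10 2-methoxybenzoyl chloride; 11 diethylamine
Product: 12 N,N-diethyl-2-methoxybenzamide
Conditions: aq NaOH, CH2Cl2, 0 → 23 °C
Reagents that add atoms: none
Why: Schotten–Baumann acylation of a secondary amine by an acid chloride.

Step 5
Reactants: 12 N,N-diethyl-2-methoxybenzamide; 13 3-bromo-2-methylprop-1-ene
Product: 16 N,N-diethyl-2-methoxy-6-(2-methylprop-2-en-1-yl)benzamide, via ortho-lithiated amide 14 (not isolated), via arylmagnesium bromide 15 (not isolated)
Conditions: s-BuLi, TMEDA, THF, −78 °C; MgBr2·OEt2, −78 → 0 °C; then 13, 0 → 23 °C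
Reagents that add atoms: none
Why: Directed ortho-metalation; the diethylamide directs s-BuLi to the only free ortho position, transmetalation to magnesium suppresses self-condensation, and the arylmagnesium is allylated by the allylic bromide.

Step 6
Reactants: 16 N,N-diethyl-2-methoxy-6-(2-methylprop-2-en-1-yl)benzamide
Product: 18 1,8-dimethoxy-3-methylnaphthalene, via lithium naphtholate 17 (not isolated)
Conditions: LiN(i-Pr)2 (1.3 equiv), THF, −78 → 23 °C; then MeI (4 equiv), DMF, 23 → 40 °C
Reagents that add atoms: iodomethane, CI
Why: Anionic benzamide annulation followed by Williamson ether synthesis; the base removes a benzylic-allylic proton, the terminal carbon of the allyl anion attacks the amide carbonyl in a six-membered closure, loss of diethylamide and enolisation give naphtholate 17, which is O-methylated in the same flask.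

Step 7
Reactants: 18 1,8-dimethoxy-3-methylnaphthalene
Product: 19 1-bromo-4,5-dimethoxy-2-methylnaphthalene
Conditions: NBS (1.0 equiv), MeCN, 0 °C
Reagents that add atoms: N-bromosuccinimide, O=C1CCC(=O)N1Br
Why: Electrophilic aromatic bromination at C4 of 18, the position para to a methoxy group and ortho to the methyl group in the more electron-rich ring.

Step 8
Reactants: 19 1-bromo-4,5-dimethoxy-2-methylnaphthalene; 9 (S)-5-bromo-6,8-dimethoxy-1,3-dimethyl-3,4-dihydroisoquinoline
Product: 22 O-methylancistrocladinine [(S)-5-(4,5-dimethoxy-2-methylnaphthalen-1-yl)-6,8-dimethoxy-1,3-dimethyl-3,4-dihydroisoquinoline], via naphthyllithium 20 (not isolated), via lithium triisopropyl borate 21 (not isolated)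
Conditions: 19, n-BuLi, THF, −78 °C; B(OiPr)3, −78 → 23 °C; then 9, Pd(OAc)2 (5 mol %), SPhos (10 mol %), aq K3PO4, toluene/THF/H2O, 90 °C
Reagents that add atoms: none
Why: Bromine–lithium exchange and borylation give ate complex 21, which enters a Suzuki–Miyaura coupling with 9 without isolation; SPhos is suited to tetra-ortho-substituted biaryls, the phosphate base does not touch C3, and the new axis forms as a mixture of atropo-diastereomers.

**Compound list**
1 | 1-bromo-3,5-dimethoxybenzene | COc1cc(Br)cc(OC)c1 | starting material
2 | (R)-2-methyloxirane ((R)-propylene oxide) | C[C@@H]1CO1 | starting material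
3 | 3,5-dimethoxyphenylmagnesium bromide | COc1cc(OC)cc([Mg]Br)c1 | intermediate (not isolated)
4 | (R)-1-(3,5-dimethoxyphenyl)propan-2-ol | C[C@@H](O)Cc1cc(OC)cc(OC)c1 | intermediate
5 | (R)-1-(2-bromo-3,5-dimethoxyphenyl)propan-2-ol | C[C@@H](O)Cc1cc(OC)cc(OC)c1Br | intermediate
6 | acetonitrile | CC#N | starting material
7 | (R)-1-(2-bromo-3,5-dimethoxyphenyl)propan-2-yl trifluoromethanesulfonate | C[C@@H](OS(=O)(=O)C(F)(F)F)Cc1cc(OC)cc(OC)c1Br | intermediate (not isolated)
8 | N-[(S)-1-(2-bromo-3,5-dimethoxyphenyl)propan-2-yl]acetonitrilium trifluoromethanesulfonate | CC#[N+][C@@H](C)Cc1cc(OC)cc(OC)c1Br.[O-]S(=O)(=O)C(F)(F)F | intermediate (not isolated)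
9 | (S)-5-bromo-6,8-dimethoxy-1,3-dimethyl-3,4-dihydroisoquinoline | COc1cc(OC)c(Br)c2c1C(C)=N[C@@H](C)C2 | intermediate
10 | 2-methoxybenzoyl chloride | COc1ccccc1C(=O)Cl | starting material
11 | diethylamine | CCNCC | starting material
12 | N,N-diethyl-2-methoxybenzamide | CCN(CC)C(=O)c1ccccc1OC | intermediate
13 | 3-bromo-2-methylprop-1-ene (methallyl bromide) | C=C(C)CBr | starting material
14 | [2-(diethylcarbamoyl)-3-methoxyphenyl]lithium | [Li]c1cccc(OC)c1C(=O)N(CC)CC | intermediate (not isolated)
15 | [2-(diethylcarbamoyl)-3-methoxyphenyl]magnesium bromide | Br[Mg]c1cccc(OC)c1C(=O)N(CC)CC | intermediate (not isolated)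
16 | N,N-diethyl-2-methoxy-6-(2-methylprop-2-en-1-yl)benzamide | CCN(CC)C(=O)c1c(CC(C)=C)cccc1OC | intermediate
17 | lithium 8-methoxy-3-methylnaphthalen-1-olate | [Li+].[O-]c1cc(C)cc2cccc(OC)c12 | intermediate (not isolated)
18 | 1,8-dimethoxy-3-methylnaphthalene | COc1cc(C)cc2cccc(OC)c12 | intermediate
19 | 1-bromo-4,5-dimethoxy-2-methylnaphthalene | COc1cc(C)c(Br)c2cccc(OC)c12 | intermediate
20 | (4,5-dimethoxy-2-methylnaphthalen-1-yl)lithium | [Li]c1c(C)cc(OC)c2c(OC)cccc12 | intermediate (not isolated)
21 | lithium (4,5-dimethoxy-2-methylnaphthalen-1-yl)tri(propan-2-yloxy)borate | [Li+].CC(C)O[B-](OC(C)C)(OC(C)C)c1c(C)cc(OC)c2c(OC)cccc12 | intermediate (not isolated)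
22 | O-methylancistrocladinine | COc1cc(OC)c(-c2c(C)cc(OC)c3c(OC)cccc23)c2c1C(C)=N[C@@H](C)C2 | target

**Step count**
Total steps: 8 (steps 1–3 make the isoquinoline half, steps 4–7 the naphthalene half, step 8 joins them). Amide 12 is also a catalogue compound; buying it removes step 4.
Longest linear sequence: 5 steps (10 → 12 → 16 → 18 → 19 → 22).

**Three steps most likely to fail**

Step 3 (proposed new annulation). The triflate 7 may ionise, which would erode the ee or allow a hydride shift, or it may eliminate to the propenylarene or alkylate a second arene. The ee of 9 must be checked by chiral HPLC. The fallback uses known chemistry and sets out from 5. Mitsunobu azidation (PPh3, DIAD, (PhO)2P(O)N3, THF, 0 °C) proceeds with inversion to give (S)-1-(2-azidopropyl)-2-bromo-3,5-dimethoxybenzene F1. Staudinger reduction (PPh3, THF/H2O, 50 °C), which keeps the aryl bromide, gives (S)-1-(2-bromo-3,5-dimethoxyphenyl)propan-2-amine F2. Acetylation (Ac2O, Et3N, CH2Cl2) gives N-[(S)-1-(2-bromo-3,5-dimethoxyphenyl)propan-2-yl]acetamide F3. Bischler–Napieralski cyclisation (POCl3, MeCN, 80 °C) then comes back to the route at 9.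

Step 8 (hindered one-flask coupling). The electron-rich, hindered naphthyl borate may protodeboronate or transmetalate too slowly, and the imine nitrogen may bind palladium. The fallback sets out from 19 and 9 and replaces the aqueous, base-mediated boron coupling by an anhydrous, base-free organozinc coupling. Naphthyllithium 20 (n-BuLi, THF, −78 °C) is transmetalated with ZnCl2 to (4,5-dimethoxy-2-methylnaphthalen-1-yl)zinc chloride F4. Negishi coupling of this reagent with 9 (Pd2(dba)3, RuPhos, THF/NMP, 60 °C) comes back to the route at 22.

Step 5 (allylation of the ortho-metalated benzamide). The hindered arylmetal may condense with the amide or allylate incompletely. The fallback sets out from 12 and forms the aryl–allyl bond by cross-coupling instead of nucleophilic substitution. The ortho-lithiated amide 14 is quenched with I2 to give N,N-diethyl-2-iodo-6-methoxybenzamide F5. Suzuki–Miyaura allylation with 2-methylallylboronic acid pinacol ester (Pd(dppf)Cl2, K2CO3, dioxane/H2O, 90 °C) comes back to the route at 16; the symmetric methallyl unit gives no regioisomers.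

**Further compounds**
F1 | step 3 | (S)-1-(2-azidopropyl)-2-bromo-3,5-dimethoxybenzene | C[C@H](N=[N+]=[N-])Cc1cc(OC)cc(OC)c1Br
F2 | step 3 | (S)-1-(2-bromo-3,5-dimethoxyphenyl)propan-2-amine | C[C@H](N)Cc1cc(OC)cc(OC)c1Br
F3 | step 3 | N-[(S)-1-(2-bromo-3,5-dimethoxyphenyl)propan-2-yl]acetamide | CC(=O)N[C@@H](C)Cc1cc(OC)cc(OC)c1Br
F4 | step 8 | (4,5-dimethoxy-2-methylnaphthalen-1-yl)zinc chloride | Cl[Zn]c1c(C)cc(OC)c2c(OC)cccc12
F5 | step 5 | N,N-diethyl-2-iodo-6-methoxybenzamide | CCN(CC)C(=O)c1c(I)cccc1OC
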